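The runs were generated by integration for an exercise.

Count the ligand.

| setting | beta | theta | teal | red | amber |
|---|---|---|---|---|---|
| starting complex | 0.060 M | 0.060 M | 0.060 M | 0.20 M | 0.60 M |
| incoming ligand | 0.22 M | 0.22 M | 0.220 M | 0.220 M | 0.220 M |
| protic impurity | 0.13 M | 0.40 M | 0.200 M | 0.200 M | 0.200 M |
| remark | run made earlier | run made earlier |  |  |  |
| time |  |  | 25 h | 25 h | 25 h |

- beta (time / h: complex with three exchanged / %, starting complex / %): 1.33: 0.3, 11.3; 2.50: 1.9, 2.0; 4.00: 2.7, 0.2; 8.00: 3.7, 0.6; 15.0: 6.6, 0
- theta (time / h: complex with three exchanged / %, starting complex / %): 3.00: 1.3, 1.5; 6.00: 2.7, 0; 10.0: 2.8, 0.6; 12.0: 2.4, 0; 15.0: 3.2, 0.4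

(standard deviation of a reading: 0.5 percentage points)

- what was read earlier has a scatter of 0.5 percentage points, one standard deviation
- "hardly changes" means that all values lie within two and a half points (for a concentration: within two and a half percent of the largest)

1. [complex with three exchanged] at the end for teal, red, amber, in this order
2. the course of these numbers from the first flask to the last (falls, then rises / falls all the way / rises, then falls / rises all the way / hardly changes)

Each exchange on a complex takes one incoming ligand, so in the teal flask, with 3.67 incoming ligand per starting complex charged, this ratio, the ligand budget, is the ceiling on exchanges per complex charged, and you can draw the row against it. At low charge the budget stands above the 3 exchanges the product needs, so you take the fraction of the charge standing as complex with three exchanged from the runs, 6.6 % in beta and 3.2 % in theta at 15.0 h, with the impurity of teal lying between theirs, and the row climbs with the charge. The first knee lies where the budget reaches 3, at a charge of 0.0733 M, and past it the ceiling on that fraction is the budget over 3, which for the red flask, with a budget of 1.10, is 36.7 %, still higher than those readings, so you expect red to stand above teal in concentration. The second knee lies where the budget reaches one: the budget of red stands above one, and the budget of the amber flask, at 0.367, stands below one. Starting complex fades early in the beta run, with a reading of 11.3 % left at 1.33 h, so you expect the first exchange in amber to take up its budget of 0.367 and the curve to come down below teal: the row rises, then falls.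

The forecast parts from this reckoning at the red flask: it gives 0.0033 M, 4.000 × 10⁻⁴ M and 2.000 × 10⁻⁵ M, a course that falls all the way, with the words “Stoichiometry then dominates.”

The flasks end at 0.00334 M, 0.00491 M and 6.75 × 10⁻⁴ M, a course that rises, then falls, with red and amber above the forecast.

    complex with one exchanged + incoming ligand ⇌ leaving ligand + complex with two exchanged (K = 1.20, k = 0.00220 /M/s)
    complex with three exchanged → over-reaction product (k = 1.90 × 10⁻⁵ /s)
    complex with two exchanged + incoming ligand ⇌ leaving ligand + complex with three exchanged (K = 0.710, k = 5.70 × 10⁻⁵ /M/s)
    protic impurity + starting complex → quenched substrate (k = 0.00170 /M/s)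
    complex with three exchanged + incoming ligand ⇌ leaving ligand + complex with four exchanged (K = 0.500, k = 6.20 × 10⁻⁴ /M/s)
    starting complex + incoming ligand ⇌ leaving ligand + complex with one exchanged (K = 6.40, k = 0.00140 /M/s)

The amber flask shows the budget at work: against its 0.367 ligand per complex charged, leaving ligand per complex charged stands at 0.331, with 9.67 % of the incoming ligand left at the end. Yet complex with three exchanged in amber ends at 6.75 × 10⁻⁴ M, and the same run without the way back from leaving ligand and complex with one exchanged to starting complex and incoming ligand ends at 1.78 × 10⁻⁵ M, so that way back is the largest single effect on this number. The red flask has used about half of its budget of 1.10, with leaving ligand per complex charged at 0.555 and quenched substrate at 70.0 %.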